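**Strategy.** The target is a trans-3,4-disubstituted γ-butyrolactone (ring A: O1, C2, C3, C4, C5) with a pyronylmethyl arm (C7) on C3 and a 3,4-dimethoxybenzyl arm (C8) on C4. The route exploits the C8–C4–C3 triad: in the precursor these three carbons are a cyclopropane fused to ring A, with C3 activated by the lactone carbonyl and an ester. In one flask an arylcopper reagent opens the cyclopropane at C8 and the C3 enolate set free is alkylated by a bromomethylpyrone, forming C8–aryl and C3–C7. The precursor is the bicyclic lactone ester made from (R)-epichlorohydrin, which already carries C4. Decarboxylation and equilibration at C3 finish the synthesis.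

Key step: step 4

Remark: the SMILES is read as the (3R,4R) trans lactone. C3 of a γ-lactone is not expected to equilibrate at a useful rate in hot aqueous acid, so its configuration is settled in a separate base step after the decarboxylation.

**Step 1**
Reactants: 1 (R)-epichlorohydrin; 2 dimethyl malonate
Product: 6 methyl (1S,5R)-2-oxo-3-oxabicyclo[3.1.0]hexane-1-carboxylate, via chlorohydrin malonate 3 (not isolated), via epoxide malonate 4 (not isolated), via cyclopropylcarbinol diester 5 (not isolated)
Conditions: NaOMe (1.2 equiv), 2 (1.3 equiv), MeOH, 0 °C to reflux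
Reagents that add atoms: none
Why: Tandem epoxide opening, epoxide transposition, 3-exo-tet cyclopropanation and lactonization: the malonate anion attacks the CH2 end of the epoxide, the alkoxide of 3 displaces chloride to give 4, the malonate carbanion opens 4 with inversion at the stereogenic carbon, and the alkoxide of 5 closes onto the cis ester, so that the stereogenic carbon of 1 becomes C5 (R) and the cis ring fusion fixes C1 (S).

**Step 2**
Reactants: 7 ethyl 3-methylbut-2-enoate; 8 diethyl oxalate
Product: 10 ethyl 4-methyl-2-oxo-2H-pyran-6-carboxylate, via potassium dienolate 9 (not isolated)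
Conditions: KOEt (1.05 equiv), EtOH/toluene, 0 °C to rt; then MsOH (1.2 equiv), toluene, 80 °C, EtOH distilled off
Reagents that add atoms: none
Why: Vinylogous Claisen condensation at a γ-methyl group of 7 with the oxalate gives the stabilized enolate 9, and on acidification the enol hydroxyl lactonizes onto the unsaturated ester with loss of ethanol to form the 2-pyrone.

**Step 3**
Reactants: 10 ethyl 4-methyl-2-oxo-2H-pyran-6-carboxylate
Product: 11 ethyl 4-(bromomethyl)-2-oxo-2H-pyran-6-carboxylate
Conditions: NBS (1.05 equiv), AIBN (5 mol %), PhCF3, 85 °C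
Reagents that add atoms: N-bromosuccinimide, O=C1CCC(=O)N1Br
Why: Wohl–Ziegler radical bromination, in which the 4-methyl group is the only allylic C–H position and the electron-poor pyrone ring should resist electrophilic bromination at the low bromine concentration of a radical chain.

**Step 4**
Reactants: 6 methyl (1S,5R)-2-oxo-3-oxabicyclo[3.1.0]hexane-1-carboxylate; 12 4-bromo-1,2-dimethoxybenzene; 11 ethyl 4-(bromomethyl)-2-oxo-2H-pyran-6-carboxylate
Product: 15 methyl (3R,4R)-4-(3,4-dimethoxybenzyl)-3-{[6-(ethoxycarbonyl)-2-oxo-2H-pyran-4-yl]methyl}-2-oxotetrahydrofuran-3-carboxylate, via (3,4-dimethoxyphenyl)magnesium bromide 13 (not isolated), via bromomagnesium lactone enolate 14 (not isolated)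
Conditions: 12, Mg (1.1 equiv), THF, 40 °C; the resulting 13 (1.0 equiv) added to 6 (1.05 equiv), CuI (10 mol %), THF, −40 to −20 °C; then 11 (1.1 equiv), DMPU, −20 °C to rt; aq. NH4Cl
Reagents that add atoms: none
Why: The Grignard reagent 13 and CuI give an arylcopper species that attacks the unsubstituted cyclopropane carbon C6 of 6 (C8 of the target) in an SN2-like homoconjugate addition, breaking the C1–C6 bond so that C1 (C3 of the target) leaves as the chelated enolate 14, stabilized by the lactone and the ester carbonyl. The closest known reaction type is the copper-catalysed opening of 2-oxo-3-oxabicyclo[3.1.0]hexane-1-carboxylates by Grignard reagents, and C-alkylation of the resulting α-alkoxycarbonyl lactone enolates by benzylic or allylic bromides is equally established; here the two are run in one flask. No ring is closed, and the ring-fusion carbon C5 of 6 is not touched, so C4 of 15 keeps the R configuration. The new quaternary centre C3 is controlled by the C4 substituent: bromide 11 should approach the planar enolate on the face opposite the freshly formed 3,4-dimethoxybenzyl group, which places the pyronylmethyl group trans to it (3R). The step needs attack at the cyclopropane CH2 and not at the lactone or ester carbonyls, and SN2 displacement at CH2Br and not addition to the pyrone. The first is secured by copper catalysis at low temperature together with the strain and double activation of the fused cyclopropane, the second by keeping 13 as the limiting reagent so that only the soft, weakly basic malonate-type enolate meets 11, with DMPU loosening the magnesium chelate.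

**Step 5**
Reactants: 15 methyl (3R,4R)-4-(3,4-dimethoxybenzyl)-3-{[6-(ethoxycarbonyl)-2-oxo-2H-pyran-4-yl]methyl}-2-oxotetrahydrofuran-3-carboxylate
Product: 17 4-{[(4R)-4-(3,4-dimethoxybenzyl)-2-oxotetrahydrofuran-3-yl]methyl}-2-oxo-2H-pyran-6-carboxylic acid as a mixture of C3 epimers, via lactone diacid 16 (not isolated)
Conditions: 6 M aq. HCl/AcOH (1:1), 100 °C; concentration with toluene
Reagents that add atoms: water, O
Why: Acid-catalysed hydrolysis of both esters and decarboxylation of the malonic-type acid 16 through its enol, under conditions that should spare the aryl methyl ethers, the 2-pyrone and (after concentration) the γ-lactone; C4 has no acidic hydrogen and stays R, while C3 is expected to form as both epimers because the enol is protonated under kinetic control.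

**Step 6**
Reactants: 17 4-{[(4R)-4-(3,4-dimethoxybenzyl)-2-oxotetrahydrofuran-3-yl]methyl}-2-oxo-2H-pyran-6-carboxylic acid (C3 epimers)
Product: 18 4-{[(3R,4R)-4-(3,4-dimethoxybenzyl)-2-oxotetrahydrofuran-3-yl]methyl}-2-oxo-2H-pyran-6-carboxylic acid (target)
Conditions: DBU (3 equiv), dry MeCN, 60 °C; then 1 M aq. HCl; crystallization
Reagents that add atoms: none
Why: Base-mediated epimerization through the lactone enolate, in which reversible deprotonation at C3 by the non-nucleophilic amidine should funnel the mixture to the more stable trans lactone (3R), while the pyrone is deactivated as its carboxylate and C4 cannot be deprotonated.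

**Compound list**
1 | (R)-epichlorohydrin, (2R)-2-(chloromethyl)oxirane | ClC[C@H]1CO1 | starting material
2 | dimethyl malonate | COC(=O)CC(=O)OC | starting material
3 | dimethyl 2-[(2R)-3-chloro-2-hydroxypropyl]propanedioate (as sodium alkoxide) | COC(=O)C(C(=O)OC)C[C@@H](O)CCl | intermediate
4 | dimethyl 2-{[(2R)-oxiran-2-yl]methyl}propanedioate | COC(=O)C(C(=O)OC)C[C@@H]1CO1 | intermediate
5 | dimethyl (2R)-2-(hydroxymethyl)cyclopropane-1,1-dicarboxylate (as sodium alkoxide) | OC[C@@H]1CC1(C(=O)OC)C(=O)OC | intermediate
6 | methyl (1S,5R)-2-oxo-3-oxabicyclo[3.1.0]hexane-1-carboxylate | O=C1OC[C@@H]2C[C@]12C(=O)OC | intermediate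
7 | ethyl 3-methylbut-2-enoate | CCOC(=O)C=C(C)C | starting material
8 | diethyl oxalate | CCOC(=O)C(=O)OCC | starting material
9 | potassium enolate of diethyl 4-methyl-2-oxohex-4-enedioate (double-bond geometry not fixed) | CCOC(=O)C([O-])=CC(C)=CC(=O)OCC.[K+] | intermediate
10 | ethyl 4-methyl-2-oxo-2H-pyran-6-carboxylate | CCOC(=O)c1cc(C)cc(=O)o1 | intermediate
11 | ethyl 4-(bromomethyl)-2-oxo-2H-pyran-6-carboxylate | CCOC(=O)c1cc(CBr)cc(=O)o1 | intermediate
12 | 4-bromo-1,2-dimethoxybenzene | COc1ccc(Br)cc1OC | starting material
13 | (3,4-dimethoxyphenyl)magnesium bromide | COc1ccc([Mg]Br)cc1OC | intermediate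
14 | bromomagnesium enolate of methyl (4R)-4-(3,4-dimethoxybenzyl)-2-oxotetrahydrofuran-3-carboxylate | COc1ccc(C[C@H]2COC(=O)C2=C(OC)O[Mg]Br)cc1OC | intermediate
15 | methyl (3R,4R)-4-(3,4-dimethoxybenzyl)-3-{[6-(ethoxycarbonyl)-2-oxo-2H-pyran-4-yl]methyl}-2-oxotetrahydrofuran-3-carboxylate | COc1ccc(C[C@H]2COC(=O)[C@@]2(Cc2cc(C(=O)OCC)oc(=O)c2)C(=O)OC)cc1OC | intermediate
16 | (3R,4R)-3-[(6-carboxy-2-oxo-2H-pyran-4-yl)methyl]-4-(3,4-dimethoxybenzyl)-2-oxotetrahydrofuran-3-carboxylic acid | COc1ccc(C[C@H]2COC(=O)[C@@]2(Cc2cc(C(=O)O)oc(=O)c2)C(=O)O)cc1OC | intermediate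
17 | 4-{[(4R)-4-(3,4-dimethoxybenzyl)-2-oxotetrahydrofuran-3-yl]methyl}-2-oxo-2H-pyran-6-carboxylic acid, mixture of C3 epimers | COc1ccc(C[C@H]2COC(=O)C2Cc2cc(C(=O)O)oc(=O)c2)cc1OC | intermediate
18 | 4-{[(3R,4R)-4-(3,4-dimethoxybenzyl)-2-oxotetrahydrofuran-3-yl]methyl}-2-oxo-2H-pyran-6-carboxylic acid | COc1ccc(C[C@H]2COC(=O)[C@@H]2Cc2cc(C(=O)O)oc(=O)c2)cc1OC | target

**Step count.** Total: 6 steps. Longest linear sequence: 5 steps (steps 2, 3, 4, 5, 6, from ethyl 3-methylbut-2-enoate).

**Steps most likely to fail**

1. Step 4 (key step). The chelated magnesium enolate 14 may alkylate too slowly and be protonated on work-up, or residual copper and magnesium species may add to the pyrone of 11. The fallback sets out from 6 and 13 and comes back at 15. The opening is run alone (CuI cat., THF, −40 °C) and quenched with dilute HCl to give methyl (4R)-4-(3,4-dimethoxybenzyl)-2-oxotetrahydrofuran-3-carboxylate F1, which is isolated. F1 is then deprotonated with K2CO3 in acetone at room temperature and alkylated with 11, so that a potassium enolate meets the pyrone in the absence of any organometallic reagent, again on the face opposite the benzyl group.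

2. Step 6. Proton exchange at C3 may be too slow with an amidine base, or the pyrone may be eroded before equilibrium is reached. The fallback sets out from 17 and comes back at 18. 17 is treated with NaOMe in MeOH at 50 °C, the classical medium for cis-to-trans equilibration of 3,4-disubstituted butyrolactones. Methoxide is expected to open the pyrone at its carbonyl carbon, giving the acyclic salt disodium 6-methoxy-4-{[(3R,4R)-4-(3,4-dimethoxybenzyl)-2-oxotetrahydrofuran-3-yl]methyl}-2-oxido-6-oxohexa-2,4-dienoate F2, in which C3 settles as trans. Acidification and heating in aqueous HCl/AcOH should then re-close the pyrone by the same enol lactonization that builds it in step 2.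

3. Step 3. Bromination of the ring, double bromination of the methyl group or decomposition of the reactive bromide during isolation may lower the supply of 11. The fallback sets out from 10 and comes back at 11 and replaces the radical halogenation by an oxidation–activation sequence. SeO2 in refluxing dioxane oxidizes the 4-methyl group to ethyl 4-formyl-2-oxo-2H-pyran-6-carboxylate F3. Luche reduction (NaBH4, CeCl3·7H2O, MeOH, −40 °C) gives ethyl 4-(hydroxymethyl)-2-oxo-2H-pyran-6-carboxylate F4. Appel bromination (CBr4, PPh3, CH2Cl2, 0 °C) converts F4 into 11.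

**Further compounds**
F1 | step 4 | methyl (4R)-4-(3,4-dimethoxybenzyl)-2-oxotetrahydrofuran-3-carboxylate (C3 epimers) | COc1ccc(C[C@H]2COC(=O)C2C(=O)OC)cc1OC
F2 | step 6 | disodium 6-methoxy-4-{[(3R,4R)-4-(3,4-dimethoxybenzyl)-2-oxotetrahydrofuran-3-yl]methyl}-2-oxido-6-oxohexa-2,4-dienoate (double-bond geometry not fixed) | COC(=O)C=C(C[C@@H]1[C@@H](Cc2ccc(OC)c(OC)c2)COC1=O)C=C([O-])C(=O)[O-].[Na+].[Na+]
F3 | step 3 | ethyl 4-formyl-2-oxo-2H-pyran-6-carboxylate | CCOC(=O)c1cc(C=O)cc(=O)o1
F4 | step 3 | ethyl 4-(hydroxymethyl)-2-oxo-2H-pyran-6-carboxylate | CCOC(=O)c1cc(CO)cc(=O)o1
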